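## The problem

The target is achiral: a fully substituted 4-hydroxy-2-pyrone (ring A: O1, C2 lactone carbonyl, C3, C4–OH, C5–CH3, C6–C2H5) joined through one CH2 group at C3 to a hexasubstituted acylphloroglucinol (ring B: C1' bridge, C2'–OH, C3' prenyl, C4'–OH, C5' 2-methylpropanoyl, C6'–OCH3). With no stereocentre, the difficulty is regiochemical. Three different carbon substituents must be placed between three oxygens on ring B, and ring A must be attached at C1' only. The usual way to such bridges, condensing a finished pyrone and a phloroglucinol with formaldehyde, joins two nucleophiles of similar reactivity and is prone to symmetrical dimers. The prenyl group at C3' lies between two phenols and is lost to chroman formation or HX addition under strong protic or Lewis acid. The C4' hydroxyl is chelated to the ketone and hindered, whereas the C2' hydroxyl is not. The enabling feature is that C2, C3 and C4 of ring A are a malonyl unit which, through the C3–CH2–C1' link and the neighbouring C2' oxygen, folds back into a 2-oxochromane-3-carboxylic acid. In that form C2 is already an aryl ester with a built-in leaving group, C4 is a carboxyl that can be activated, and C2'–OH is masked while the lactone lasts. The rest of ring A (O1, C5, C6 with methyl and ethyl) is the enol of pentan-3-one.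

## Retrosynthesis

**17 from 16.** The last bond cut is the Si–O bond of a single tert-butyldimethylsilyl ether on O4' in 16. Buffered fluoride removes it without acid, which the prenyl group between two free phenols would not tolerate. The C2' and pyrone hydroxyls need no protection because both are created by the key step.

**16 from 12 and 14.** Ring A is cut at C4–C5 and O1–C2. The neighbouring cuts are less attractive: a cut at the CH2 bridge returns to the formaldehyde coupling and its dimers, and a cut at C3–C4 needs an ester enolate beside an enol ester. The chosen cut leaves acid chloride 12, a bicyclic chromanone that already carries every ring B substituent and the bridge, and the five-carbon silyl enol ether 14. The forward reaction must C-acylate 14 with the acid chloride to give triketone 15. The enol oxygen of 15 must then take over the aryl ester carbonyl and release O2'. Both carbonyls hang on C3, so the reverse order of the two acylations converges on the same pyrone.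

**12 from 11 and 10.** The C–Cl bond is traced to a silyl ester, and both Si–O bonds of 11 to the hydroxy acid 10. Capping O4' as an ester was set aside because acylating a chelated, hindered phenol needs a nucleophilic catalyst. Such a catalyst can open the activated aryl lactone, and the anhydride would also engage the malonic carboxyl. Silylating both acidic sites of 10 at once needs no chemoselection. The silyl ester of 11 then gives 12 with oxalyl chloride without liberating HCl next to the prenyl group.

**10 from 6, 7 and formaldehyde.** Three bonds are cut: C1'–CH2, CH2–C3 and the lactone O–C2. Forward, 7 and formaldehyde give the alkylidene 8, ketone 6 adds through its ring carbon to give 9, and the neighbouring phenol closes the lactone with loss of acetone. Ketone 6 has one free ring carbon and one hydroxyl next to it, the unchelated one, so the substrate fixes both the site of attack and the lactonising oxygen. This step replaces the intermolecular bridge-forming coupling by a reaction in which only one partner is an arene.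

**6 from 4 and 5; 4 from 1 and 2.** The C3'–prenyl bond and then the aryl–acyl bond are cut, leading to 5-methoxyresorcinol 1, prenyl bromide 5 and 2-methylpropanenitrile 2. These are the only two steps whose regiochemistry is not forced by the substrate. Acylation must go para to one hydroxyl of 1, not between the two. Prenylation must go to the carbon between the two oxygens of 4. Both preferences have classical analogy. A directed-metalation sequence from 1 is held in reserve.

**14 from 13.** The Si–O bond is cut to pentan-3-one 13.

## Roads not taken

**Alternative 1:** The cut goes through ring B itself, at C1'–C6' and C4'–C5'. A Diels–Alder reaction between methoxy ynone A2 and the prenylated bis(silyloxy)diene A3, followed by loss of the acetal methoxy group as methoxytrimethylsilane, would aromatise to A1. A1 is identical with ketone 6 of the chosen route.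
- Merits: all six positions of ring B are fixed by the polarisation of the two partners and none is left to electrophilic substitution. In this respect it is better than steps 1 and 2.
- Weak points: A2 is an acylated ynol ether, sensitive to hydrolysis and a sluggish dienophile because its β-carbon carries a donor. A3 needs alkylation and double silylation of an acetoacetate. Aromatisation must expel the methoxy group and not the silyloxy group on the same carbon. Several steps are spent on a compound that two steps from 1 can deliver.
- Comparison: it addresses only ring B and would still need the rest of the chosen route for the bridge and ring A. The chosen plan sets against its regiocontrol the shortness of steps 1 and 2 and a regiodefined fallback.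

**Alternative 2:** The cut is at C3–C4. In enol ester A4 a strong amide base would generate the ester enolate at the arylpropanoyl α-carbon, which attacks the methyl ester across the enol double bond and closes ring A to the bis(methoxymethyl) ether A5.
- Merits: the C–C bond is formed intramolecularly through a six-membered transition state, where the chosen plan forms it intermolecularly. No malonyl acid chloride is needed, and C4–C6 come from a simple β-keto ester.
- Weak points: the ester enolate of an enol ester can fragment by E1cB to a ketene and a β-keto ester enolate, or transfer its acyl group. The enol ester must have the Z geometry. The aryl ketone has its own α-hydrogen. Both phenols must be protected because O2' plays no structural role. Their acetals are finally removed with acid beside a prenyl group flanked by two phenols. The arylpropanoyl half is most directly reached from the same dihydrocoumarin, so the sequence is longer.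
- Comparison: the chosen plan uses a neutral carbon nucleophile under a mild Lewis acid and uses O2' as the leaving group instead of protecting it.

**Alternative 3:** The cuts are at C3–CH2 and C4–C5. Thermolysis of diazo keto ester A6 would expel dinitrogen with migration of the arylmethyl group. The resulting ketene A7 would be attacked by the enol ester carbon to close ring A as the di-O-acetate A8.
- Merits: conditions are neutral, two skeletal bonds arise from one intermediate without any reagent, and both phenols carry the same easily removed acetate.
- Weak points: A6 needs an arylacetyl unit on a hexasubstituted ring, an enol ester of a β-keto acid and a diazo transfer, which is a long preparation. The Wolff rearrangement of a 2-diazo-1,3-dicarbonyl compound needs high temperature, light or a metal. The carbene can be diverted by the prenyl alkene or by alkoxy migration. An enol ester is a weak carbon nucleophile, so the ketene may dimerise.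
- Comparison: the chosen plan obtains the C3–CH2–C1' connection from a simple condensation on the existing arene and avoids diazo chemistry. It pays with one protecting group and an acid chloride that must be used at once.

Key step: step 7

Remark: the target has no stereocentre. Compounds 10, 11, 12 and 15 carry labile stereocentres at malonyl or diketone carbons and are handled as stereoisomer mixtures. The geometry of 14 is immaterial because both of its olefinic carbons end as sp2 ring atoms.

## Route

Step 1
Reactants: 1 5-methoxyresorcinol; 2 2-methylpropanenitrile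
Product: 4 1-(2,4-dihydroxy-6-methoxyphenyl)-2-methylpropan-1-one, via ketiminium chloride 3 (not isolated)
Conditions: ZnCl2, HCl (g), Et2O, 0 °C; then H2O, 100 °C
Reagents that add atoms: water, O
Why: Houben–Hoesch acylation; the nitrilium species should attack one of the two equivalent ring carbons para to a hydroxyl rather than the carbon between the hydroxyls, the isomer from the latter attack is expected to be separable, and these conditions spare the methyl ether that ends ortho to the ketone.

Step 2
Reactants: 4 1-(2,4-dihydroxy-6-methoxyphenyl)-2-methylpropan-1-one; 5 1-bromo-3-methylbut-2-ene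
Product: 6 1-[2,4-dihydroxy-6-methoxy-3-(3-methylbut-2-en-1-yl)phenyl]-2-methylpropan-1-one
Conditions: 5 (1.0 equiv), 10% aq KOH, 0 °C → rt
Reagents that add atoms: none
Why: C-alkylation of an ambident phenoxide in water, where hydrogen bonding to oxygen disfavours O-alkylation; the carbon between the two oxygens is the site favoured by bond fixation in chelated 2,4-dihydroxyaryl ketones (as in their nuclear methylation and allylation), and limiting the bromide should hold back dialkylation.

Step 3
Reactants: 6 1-[2,4-dihydroxy-6-methoxy-3-(3-methylbut-2-en-1-yl)phenyl]-2-methylpropan-1-one; 7 2,2-dimethyl-1,3-dioxane-4,6-dione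
Product: 10 7-hydroxy-5-methoxy-8-(3-methylbut-2-en-1-yl)-6-(2-methylpropanoyl)-2-oxochromane-3-carboxylic acid, via methylidene Meldrum's acid 8 (not isolated), via benzyl Meldrum's acid adduct 9 (not isolated)
Conditions: 7 and (CH2O)n premixed, L-proline (10 mol%), MeCN, rt; then 6, rt → 45 °C
Reagents that add atoms: formaldehyde (as paraformaldehyde), C=O
Why: Three-component Knoevenagel–Michael–lactonisation of a phenol, an aldehyde and Meldrum's acid; 8 is trapped by the only free ring carbon of 6, the adjacent unchelated hydroxyl opens the dioxanedione with loss of acetone, and the temperature is kept below that at which the malonic half-ester decarboxylates.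

Step 4
Reactants: 10 7-hydroxy-5-methoxy-8-(3-methylbut-2-en-1-yl)-6-(2-methylpropanoyl)-2-oxochromane-3-carboxylic acid
Product: 11 tert-butyldimethylsilyl 7-[(tert-butyldimethylsilyl)oxy]-5-methoxy-8-(3-methylbut-2-en-1-yl)-6-(2-methylpropanoyl)-2-oxochromane-3-carboxylate
Conditions: TBSOTf (2.1 equiv), 2,6-lutidine (3 equiv), CH2Cl2, −78 → 0 °C; cold neutral work-up, used without chromatography
Reagents that add atoms: tert-butyldimethylsilyl trifluoromethanesulfonate, CC(C)(C)[Si](C)(C)OS(=O)(=O)C(F)(F)F
Why: Exhaustive O-silylation of both acidic sites with a silyl triflate strong enough for the chelated, di-ortho-substituted phenol; the hindered, non-nucleophilic base should leave the activated aryl lactone closed.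

Step 5
Reactants: 11 tert-butyldimethylsilyl 7-[(tert-butyldimethylsilyl)oxy]-5-methoxy-8-(3-methylbut-2-en-1-yl)-6-(2-methylpropanoyl)-2-oxochromane-3-carboxylate
Product: 12 7-[(tert-butyldimethylsilyl)oxy]-5-methoxy-8-(3-methylbut-2-en-1-yl)-6-(2-methylpropanoyl)-2-oxochromane-3-carbonyl chloride
Conditions: (COCl)2 (1.2 equiv), DMF (cat.), CH2Cl2, 0 °C → rt; volatiles removed, crude 12 used at once
Reagents that add atoms: oxalyl chloride, O=C(Cl)C(=O)Cl
Why: Conversion of a silyl ester into an acid chloride by the chloroiminium reagent under neutral conditions; silicon leaves as the silyl chloride, so no HCl is set free near the prenyl group and the aryl silyl ether is retained.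

Step 6
Reactants: 13 pentan-3-one
Product: 14 (Z)-3-(trimethylsilyloxy)pent-2-ene
Conditions: TMSOTf (1.1 equiv), Et3N (1.2 equiv), Et2O, 0 °C → rt; distilled
Reagents that add atoms: trimethylsilyl trifluoromethanesulfonate, C[Si](C)(C)OS(=O)(=O)C(F)(F)F
Why: Amine-mediated O-silylation of a symmetrical ketone, which has only one regiochemical outcome and favours the Z enol ether.

Step 7
Reactants: 12 7-[(tert-butyldimethylsilyl)oxy]-5-methoxy-8-(3-methylbut-2-en-1-yl)-6-(2-methylpropanoyl)-2-oxochromane-3-carbonyl chloride; 14 (Z)-3-(trimethylsilyloxy)pent-2-ene
Product: 16 3-{[4-(tert-butyldimethylsilyloxy)-2-hydroxy-6-methoxy-3-(3-methylbut-2-en-1-yl)-5-(2-methylpropanoyl)phenyl]methyl}-6-ethyl-4-hydroxy-5-methyl-2H-pyran-2-one, via triketone lactone 15 (not isolated)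
Conditions: 14 (2 equiv), ZnCl2 (1.0 equiv), CH2Cl2–Et2O, 0 °C → rt, then 40 °C; aq NH4Cl
Reagents that add atoms: none
Why: ZnCl2 activates the acid chloride of 12, the β-carbon of 14 attacks it and chloride takes the silicon from the resulting oxocarbenium ion, which forms C4–C5 and gives triketone 15; this is the known Lewis-acid-mediated C-acylation of silyl enol ethers by acid chlorides to 1,3-diketones. In 15 the outer ketone enolises towards C5, its enol oxygen adds to the aryl lactone carbonyl, and the tetrahedral intermediate expels the C2' oxygen, a good leaving group because it is para to the ketone; this forms O1–C2, and tautomerisation gives the 4-hydroxy-2-pyrone. Ring A closes by 6-exo-trig addition–elimination, the mode by which 3,5-dioxo aryl esters lactonise and by which silyl enol ethers give 4-hydroxy-2-pyrones with malonyl dichloride. No stereocentre is formed, and the labile centres at C3 and C5 of 15 both become sp2. The step needs C- rather than O-acylation of the enol ether, which the trimethylsilyl group and ZnCl2 favour. It also needs ring closure rather than intermolecular ester formation, which is secured because O4' is silylated, O2' stays in the lactone until the acid chloride is consumed, and the enol oxygen reaches the lactone carbonyl through a six-membered transition state. Since both carbonyls sit on C3, attack of 14 on the lactone first and O-acylation by the acid chloride second would give the same product; no amine is present, so 12 is not diverted to its ketene.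

Step 8
Reactants: 16 3-{[4-(tert-butyldimethylsilyloxy)-2-hydroxy-6-methoxy-3-(3-methylbut-2-en-1-yl)-5-(2-methylpropanoyl)phenyl]methyl}-6-ethyl-4-hydroxy-5-methyl-2H-pyran-2-one
Product: 17 3-{[2,4-dihydroxy-6-methoxy-3-(3-methylbut-2-en-1-yl)-5-(2-methylpropanoyl)phenyl]methyl}-6-ethyl-4-hydroxy-5-methyl-2H-pyran-2-one
Conditions: Bu4NF (1.2 equiv), AcOH (1.2 equiv), THF, 0 °C
Reagents that add atoms: none
Why: Fluoride-induced cleavage of an aryl silyl ether; the acetic acid buffer keeps the medium from becoming basic enough to reopen the methylene bridge by retro-Michael loss of the pyrone, and no acid strong enough to cyclise the prenyl group is present.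

## Compound list

1 | 5-methoxyresorcinol (5-methoxybenzene-1,3-diol) | COc1cc(O)cc(O)c1 | starting material
2 | 2-methylpropanenitrile | CC(C)C#N | starting material
3 | 1-(2,4-dihydroxy-6-methoxyphenyl)-2-methylpropan-1-iminium chloride | COc1cc(O)cc(O)c1C(=[NH2+])C(C)C.[Cl-] | intermediate (not isolated)
4 | 1-(2,4-dihydroxy-6-methoxyphenyl)-2-methylpropan-1-one | COc1cc(O)cc(O)c1C(=O)C(C)C | intermediate
5 | 1-bromo-3-methylbut-2-ene (prenyl bromide) | CC(C)=CCBr | starting material
6 | 1-[2,4-dihydroxy-6-methoxy-3-(3-methylbut-2-en-1-yl)phenyl]-2-methylpropan-1-one | COc1cc(O)c(CC=C(C)C)c(O)c1C(=O)C(C)C | intermediate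
7 | 2,2-dimethyl-1,3-dioxane-4,6-dione (Meldrum's acid) | CC1(C)OC(=O)CC(=O)O1 | starting material
8 | 2,2-dimethyl-5-methylidene-1,3-dioxane-4,6-dione | C=C1C(=O)OC(C)(C)OC1=O | intermediate (not isolated)
9 | 5-{[2,4-dihydroxy-6-methoxy-3-(3-methylbut-2-en-1-yl)-5-(2-methylpropanoyl)phenyl]methyl}-2,2-dimethyl-1,3-dioxane-4,6-dione | CC1(C)OC(=O)C(Cc2c(O)c(CC=C(C)C)c(O)c(C(=O)C(C)C)c2OC)C(=O)O1 | intermediate (not isolated)
10 | 7-hydroxy-5-methoxy-8-(3-methylbut-2-en-1-yl)-6-(2-methylpropanoyl)-2-oxochromane-3-carboxylic acid (racemic) | O=C(O)C1Cc2c(OC)c(C(=O)C(C)C)c(O)c(CC=C(C)C)c2OC1=O | intermediate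
11 | tert-butyldimethylsilyl 7-[(tert-butyldimethylsilyl)oxy]-5-methoxy-8-(3-methylbut-2-en-1-yl)-6-(2-methylpropanoyl)-2-oxochromane-3-carboxylate (racemic) | CC(C)(C)[Si](C)(C)OC(=O)C1Cc2c(OC)c(C(=O)C(C)C)c(O[Si](C)(C)C(C)(C)C)c(CC=C(C)C)c2OC1=O | intermediate
12 | 7-[(tert-butyldimethylsilyl)oxy]-5-methoxy-8-(3-methylbut-2-en-1-yl)-6-(2-methylpropanoyl)-2-oxochromane-3-carbonyl chloride (racemic) | O=C(Cl)C1Cc2c(OC)c(C(=O)C(C)C)c(O[Si](C)(C)C(C)(C)C)c(CC=C(C)C)c2OC1=O | intermediate
13 | pentan-3-one | CCC(=O)CC | starting material
14 | (Z)-3-(trimethylsilyloxy)pent-2-ene | C/C=C(/CC)O[Si](C)(C)C | intermediate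
15 | 7-[(tert-butyldimethylsilyl)oxy]-5-methoxy-8-(3-methylbut-2-en-1-yl)-3-(2-methyl-3-oxopentanoyl)-6-(2-methylpropanoyl)chroman-2-one (mixture of stereoisomers and enol forms) | CCC(=O)C(C)C(=O)C1Cc2c(OC)c(C(=O)C(C)C)c(O[Si](C)(C)C(C)(C)C)c(CC=C(C)C)c2OC1=O | intermediate (not isolated)
16 | 3-{[4-(tert-butyldimethylsilyloxy)-2-hydroxy-6-methoxy-3-(3-methylbut-2-en-1-yl)-5-(2-methylpropanoyl)phenyl]methyl}-6-ethyl-4-hydroxy-5-methyl-2H-pyran-2-one | CCc1oc(=O)c(Cc2c(O)c(CC=C(C)C)c(O[Si](C)(C)C(C)(C)C)c(C(=O)C(C)C)c2OC)c(O)c1C | intermediate
17 | 3-{[2,4-dihydroxy-6-methoxy-3-(3-methylbut-2-en-1-yl)-5-(2-methylpropanoyl)phenyl]methyl}-6-ethyl-4-hydroxy-5-methyl-2H-pyran-2-one | CCc1oc(=O)c(Cc2c(O)c(CC=C(C)C)c(O)c(C(=O)C(C)C)c2OC)c(O)c1C | target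

## Step count and least certain steps

Total: 8 steps. Longest linear sequence: 7 steps (1 → 4 → 6 → 10 → 11 → 12 → 16 → 17); step 6 is a one-step side branch.

**Step 7 (key step).** C-acylation by the α-branched, crowded acid chloride may be slow. O-acylation of the enol ether, loss of HCl from 12 to the aryloxycarbonyl ketene (with closure through the ester carbonyl oxygen instead of the enol oxygen) or protodesilylation of 14 could then compete. The sequence may also stall at 15, or the freed hydroxyls of 16 may be acylated by unconsumed 12. The fallback gives up the annulation and bridges a separately made ring A by known chemistry. It sets out from 14 and 6 and returns at 17. Enol ether 14 with malonyl dichloride gives 6-ethyl-4-hydroxy-5-methyl-2H-pyran-2-one F1. F1 with Me2N=CH2+ I− gives the Mannich base 3-[(dimethylamino)methyl]-6-ethyl-4-hydroxy-5-methyl-2H-pyran-2-one F2. On warming with ketone 6, F2 loses dimethylamine to 6-ethyl-5-methyl-3-methylidene-2H-pyran-2,4(3H)-dione F3, which is trapped at the only free ring carbon of 6 to give 17 directly. The price is the dimer formation that the main route is designed to avoid.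

**Step 3.** Free formaldehyde may bridge two molecules of 6. Conjugate addition of the ketone-deactivated arene to 8 may be slow, and 10 may decarboxylate if warming is prolonged. The fallback places the one-carbon electrophile on the arene first. It sets out from 6 and returns at 10. Ketone 6 with Me2N=CH2+ I− gives the Mannich base 1-{3-[(dimethylamino)methyl]-4,6-dihydroxy-2-methoxy-5-(3-methylbut-2-en-1-yl)phenyl}-2-methylpropan-1-one F4. On heating with 7 in MeCN, F4 loses dimethylamine to the ortho-quinone methide 3-hydroxy-5-methoxy-6-methylidene-2-(3-methylbut-2-en-1-yl)-4-(2-methylpropanoyl)cyclohexa-2,4-dien-1-one F5. Compound 7 adds to F5 to give 9, which lactonises to 10 as in the main route.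

**Step 2.** O-alkylation, dialkylation and attack at the ring carbon next to the methoxy group may all compete with the desired C-alkylation. The fallback builds the ring substitution by directed metalation. It sets out from 1, returns at 6, and also bypasses step 1, whose outcome between the two hydroxyls is the other open regiochemical point. Compound 1 with MOMCl and i-Pr2NEt gives 1-methoxy-3,5-bis(methoxymethoxy)benzene F6. Deprotonation with n-BuLi between the two acetal oxygens and alkylation with 5 in the presence of CuI gives 5-methoxy-1,3-bis(methoxymethoxy)-2-(3-methylbut-2-en-1-yl)benzene F7. A second deprotonation with n-BuLi at one of the two equivalent remaining ring carbons, followed by N-methoxy-N,2-dimethylpropanamide, gives 1-[6-methoxy-2,4-bis(methoxymethoxy)-3-(3-methylbut-2-en-1-yl)phenyl]-2-methylpropan-1-one F8. Dilute HCl in MeOH releases 6.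

**Step 4.** Silylation of the chelated phenol may be incomplete. Excess silyl triflate may silylate the enol of the malonyl position, or base-induced opening of the activated lactone may be followed by silylation of the freed phenoxide. The fallback drops the protecting group and relies on the low nucleophilicity of the chelated, di-ortho-substituted phenol in the absence of base. It sets out from 10 and returns at 17. Acid 10 with 1-chloro-N,N,2-trimethylprop-1-en-1-amine under neutral conditions gives 7-hydroxy-5-methoxy-8-(3-methylbut-2-en-1-yl)-6-(2-methylpropanoyl)-2-oxochromane-3-carbonyl chloride F9. F9 is treated with 14 and ZnCl2 as in step 7 and gives 17 directly.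

## Further compounds

F1 | step 7 | 6-ethyl-4-hydroxy-5-methyl-2H-pyran-2-one | CCc1oc(=O)cc(O)c1C
F2 | step 7 | 3-[(dimethylamino)methyl]-6-ethyl-4-hydroxy-5-methyl-2H-pyran-2-one | CCc1oc(=O)c(CN(C)C)c(O)c1C
F3 | step 7 | 6-ethyl-5-methyl-3-methylidene-2H-pyran-2,4(3H)-dione | CCC1=C(C)C(=O)C(=C)C(=O)O1
F4 | step 3 | 1-{3-[(dimethylamino)methyl]-4,6-dihydroxy-2-methoxy-5-(3-methylbut-2-en-1-yl)phenyl}-2-methylpropan-1-one | COc1c(CN(C)C)c(O)c(CC=C(C)C)c(O)c1C(=O)C(C)C
F5 | step 3 | 3-hydroxy-5-methoxy-6-methylidene-2-(3-methylbut-2-en-1-yl)-4-(2-methylpropanoyl)cyclohexa-2,4-dien-1-one | C=C1C(=O)C(CC=C(C)C)=C(O)C(C(=O)C(C)C)=C1OC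
F6 | step 2 | 1-methoxy-3,5-bis(methoxymethoxy)benzene | COCOc1cc(OC)cc(OCOC)c1
F7 | step 2 | 5-methoxy-1,3-bis(methoxymethoxy)-2-(3-methylbut-2-en-1-yl)benzene | COCOc1cc(OC)cc(OCOC)c1CC=C(C)C
F8 | step 2 | 1-[6-methoxy-2,4-bis(methoxymethoxy)-3-(3-methylbut-2-en-1-yl)phenyl]-2-methylpropan-1-one | COCOc1c(CC=C(C)C)c(OCOC)cc(OC)c1C(=O)C(C)C
F9 | step 4 | 7-hydroxy-5-methoxy-8-(3-methylbut-2-en-1-yl)-6-(2-methylpropanoyl)-2-oxochromane-3-carbonyl chloride | O=C(Cl)C1Cc2c(OC)c(C(=O)C(C)C)c(O)c(CC=C(C)C)c2OC1=O
A1 | alternative 1 | 1-[2,4-dihydroxy-6-methoxy-3-(3-methylbut-2-en-1-yl)phenyl]-2-methylpropan-1-one | COc1cc(O)c(CC=C(C)C)c(O)c1C(=O)C(C)C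
A2 | alternative 1 | 1-methoxy-4-methylpent-1-yn-3-one | COC#CC(=O)C(C)C
A3 | alternative 1 | 1-methoxy-2-(3-methylbut-2-en-1-yl)-1,3-bis(trimethylsilyloxy)buta-1,3-diene | C=C(O[Si](C)(C)C)C(CC=C(C)C)=C(OC)O[Si](C)(C)C
A4 | alternative 2 | methyl (2Z)-2-methyl-3-({3-[6-methoxy-2,4-bis(methoxymethoxy)-3-(3-methylbut-2-en-1-yl)-5-(2-methylpropanoyl)phenyl]propanoyl}oxy)pent-2-enoate | CC/C(OC(=O)CCc1c(OCOC)c(CC=C(C)C)c(OCOC)c(C(=O)C(C)C)c1OC)=C(\C)C(=O)OC
A5 | alternative 2 | 6-ethyl-4-hydroxy-3-{[6-methoxy-2,4-bis(methoxymethoxy)-3-(3-methylbut-2-en-1-yl)-5-(2-methylpropanoyl)phenyl]methyl}-5-methyl-2H-pyran-2-one | CCc1oc(=O)c(Cc2c(OCOC)c(CC=C(C)C)c(OCOC)c(C(=O)C(C)C)c2OC)c(O)c1C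
A6 | alternative 3 | (2Z)-pent-2-en-3-yl 4-[2,4-diacetoxy-6-methoxy-3-(3-methylbut-2-en-1-yl)-5-(2-methylpropanoyl)phenyl]-2-diazo-3-oxobutanoate | C/C=C(/CC)OC(=O)C(=[N+]=[N-])C(=O)Cc1c(OC(C)=O)c(CC=C(C)C)c(OC(C)=O)c(C(=O)C(C)C)c1OC
A7 | alternative 3 | (2Z)-pent-2-en-3-yl 2-{[2,4-diacetoxy-6-methoxy-3-(3-methylbut-2-en-1-yl)-5-(2-methylpropanoyl)phenyl]methyl}-3-oxoprop-2-enoate | C/C=C(/CC)OC(=O)C(=C=O)Cc1c(OC(C)=O)c(CC=C(C)C)c(OC(C)=O)c(C(=O)C(C)C)c1OC
A8 | alternative 3 | 3-{[2,4-diacetoxy-6-methoxy-3-(3-methylbut-2-en-1-yl)-5-(2-methylpropanoyl)phenyl]methyl}-6-ethyl-4-hydroxy-5-methyl-2H-pyran-2-one | CCc1oc(=O)c(Cc2c(OC(C)=O)c(CC=C(C)C)c(OC(C)=O)c(C(=O)C(C)C)c2OC)c(O)c1C
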